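Count the catalyst: precatalyst, free catalyst and both intermediates sum to 50 µM at every moment, and the round runs through the last three forms, so the rounds are made by the released part.

    partner + precatalyst → free catalyst + spent reagent (k1 = 0.0073 /M/s)
    substrate + catalyst intermediate A → catalyst intermediate B (k2 = 48 /M/s)
    catalyst intermediate B ⇌ free catalyst + product (K3 = 0.031 M, k3 = 2.5 /s)
    partner + free catalyst ⇌ catalyst intermediate A (K4 = 27 /M, k4 = 16 /M/s)

| flask | substrate | partner | precatalyst | time |
|---|---|---|---|---|
| Sunday's | 0.050 M | 0.670 M | 50 µM | 15 min |
| Friday's | 0.050 M | 0.220 M | 50 µM | 15 min |
| Wednesday's | 0.050 M | 0.0750 M | 50 µM | 15 min |

* which of these there is most of at the end, counted by the substrate in it, Sunday's (catalyst intermediate B / substrate / product)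
* which of these there is most of at the end, counted by the substrate in it, Friday's (catalyst intermediate B / substrate / product)
* which of these there is most of at the end, counted by the substrate in it, Wednesday's (catalyst intermediate B / substrate / product)
* amount of the one of these that there is most of at the end, in percent of the substrate charged, Sunday's
* amount of the one of these that there is most of at the end, in percent of the substrate charged, Friday's
* amount of the one of these that there is most of at the end, in percent of the substrate charged, Wednesday's

Partner stands far above the catalyst; each round also takes one partner, but hold it at its charge for this reckoning and treat release as pseudo-first-order. Multiply the first step's constant by c(partner) as charged and by the time, and call this N: 4.40 for Sunday's, 1.45 for Friday's, 0.493 for Wednesday's. Replace the rising released fraction by its mean over the run, one minus (one minus exp(−N))/N, which gives, in the same order, 0.776, 0.471 and 0.210.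

Now take one released catalyst at the charged concentrations, with no product yet. Per round it spends 0.400 s as intermediate B, 0.417 s as intermediate A, and a wait as free catalyst that grows as c(partner) falls and is stretched by the back-step of intermediate A. The round time comes, in the same order, to 0.933 s, 1.17 s and 1.86 s. Sunday's round is far shorter than its release time of 204 s, so the mean may stand for the curve.

Fold these into one number, Φ = 0.748 for Sunday's, 0.362 for Friday's, 0.102 for Wednesday's. This is the round budget: mean released catalyst times time, over round time and charged substrate, or the rounds available per substrate molecule charged. If the rate followed c(substrate) proportionally, the converted fraction would be one minus exp(−Φ), and product would pass substrate above Φ = 0.693, as Sunday's does and Friday's does not. I commit to Sunday's product at 52.7%, Friday's substrate at 69.6% and Wednesday's substrate at 90.3%. One number is not quite enough: the part of Sunday's round time that stretches as c(substrate) falls is about half of it at the start, so the exponential overstates the slowing, and on that count my Sunday's figure leans low.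

The forecast, on the ground that “turnover is limited by how much catalyst has been released”, gave product at 57% (50% to 64%) for Sunday's, substrate at 70% (64% to 76%) for Friday's and substrate at 91% (87% to 94%) for Wednesday's. Its Sunday's figure stands above mine.

The flasks gave product at 57.4% for Sunday's, substrate at 69.4% for Friday's and substrate at 90.6% for Wednesday's. In Sunday's, the turning of intermediate B into free catalyst and product had 3.2% of its turnover up to the asked time behind it at 1.50 min. At 7.50 min precatalyst stood at 11.3% of the catalyst charged and product at 26.0% of the substrate charged, and half of that turnover was done by 8.09 min. Sunday's product, read back through the exponential, gives Φ of 0.853 against the budget of 0.748. Scale that budget to 1.2 × 10⁻⁵ M of precatalyst, the same flask otherwise: Φ falls to 0.180, or 16.5% product. That flask ended with 16.9% product and 83.1% substrate.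

The constants were set for the occasion; the flask was simulated.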